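The data come from a simulation for an exercise.

4 questions stood on the blue flask, and I met them with one time read from its curve.

in all of them: substrate 10 mM

| flask | temperature | remark | time |
|---|---|---|---|
| blue | −20 °C | the very flask that is asked about, followed so far |  |
| ochre | −25 °C | run made earlier |  |
| flask | −20 °C |  | 5.0 h |

| run | time / h | ring / % |
|---|---|---|
| blue | 0.833 | 27 |
| blue | 1.50 | 42 |
| blue | 2.50 | 41 |
| blue | 3.00 | 41 |
| blue | 4.00 | 38 |
| ochre | 0.833 | 16 |
| ochre | 1.50 | 24 |
| ochre | 2.50 | 29 |
| ochre | 3.00 | 31 |
| ochre | 4.00 | 35 |

(scatter of a reading: 2 percentage points)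

- dusk: at 5.0 h add substrate, 50.0% of the amount charged, then wait 1.5 h
- noon: change nothing and wait 1.5 h more
- dawn: at 5.0 h raise the temperature by 15 K, then wait 1.5 h

- percentages count the substrate that a species holds: one open dimer or idle adduct counts as two
- ring is meant together with its idle adduct
- additions bring no volume worth counting
- the numbers in the tables scatter by 2 percentage points (one standard deviation)
- candidate steps: substrate -> ring; 2 substrate -> open dimer; substrate + ring <-> idle adduct; ring <-> isomer of the product
- in an amount of ring, one idle adduct counts as one ring

* ring, in percent of the substrate first charged, at 5.0 h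
* the option that brings most further ring ("none" if no option brings more than 2 percentage points) (dusk / noon / dawn / none)
* ring present, in percent of the substrate first charged, after dusk
* ring present, in percent of the substrate first charged, after dawn

In the first instants of the blue run, ring climbed: 27% at 0.833 h, then 42% at 1.50 h. In the middle the climb stopped, with 41% at 2.50 h, each reading scattering by 2 percentage points. Midway between those last two times lies 2.00 h, and I took this as the hand-over time: the moment at which the making of ring stops outrunning its removal.

Towards the end, ring drifted down, so I carried the drift from the peak reading forward from the last reading: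

ring now = 38% − (42% − 38%) × (5.0 h − 4.00 h) / (4.00 h − 1.50 h) = 36.4%

At that pace I reckoned a loss of 2.4 points for noon.

The colder ochre run was still rising at its last reading, 35% at 4.00 h, so I put its hand-over, as an estimate, at that time or later, and took as the stretch between the two runs:

f = 4.00 h / 2.00 h = 2.00

The rise at dawn, 15 K, is 3 such gaps, so if each gap counts alike the stretch is 8.00. That puts the hand-over at 0.250 h at dawn, shorter than the 1.5 h of waiting. By this reckoning the waiting at dawn outlasted the hand-over, but the readings did not give the direction of the change, since the candidate step between ring and isomer of the product runs both ways: kinetic against thermodynamic control.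

The forecast gave 37% (34% to 40%), a little higher than my figure. It gave 53% after dusk (44% to 60%) and 27% after dawn (19% to 42%), and it chose dusk, saying “Dawn would speed the loss”.

    substrate → ring (k = 1.75 × 10⁻⁴ s⁻¹, Ea = 81.0 kJ mol⁻¹)
    2 substrate → open dimer (k = 0.00920 M⁻¹ s⁻¹, Ea = 38.0 kJ mol⁻¹)
    substrate + ring ⇌ idle adduct, settled at all times (K = 585 M⁻¹, ΔH = −5.00 kJ mol⁻¹)
    ring ⇌ isomer of the product (K = 1.59, k = 9.76 × 10⁻⁵ s⁻¹, Ea = 84.0 kJ mol⁻¹, ΔH = −86.0 kJ mol⁻¹)
    (constants at −20 °C)

The blue flask gave 37.3%, then 54.7% after dusk and 63.4% after dawn, so the best option was dawn, with a gain of 26 points against 17 points for dusk and −2.1 points for noon. The relaxation half-life of free ring and isomer of the product by that step alone, 1.21 h, was short against 5.0 h. Carried to a repeat of the flask at −35 °C, the hand-over time 2.00 h stretched by 8.00 gives 16.0 h, later than 5.0 h. At 5.00 h, that repeat held 34% free substrate and 0.317% isomer of the product.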